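Ring-B carbons C5–C10 and ring-A carbons C1–C5/C10 are numbered as in terpenoids; C11/C11′ are the linker carbons.

**Strategy.** The C2-symmetric C30 skeleton is assembled by a twofold Stille coupling of one bicyclic enol triflate onto an ethene linchpin (C9–C11 and C9′–C11′). Everything rests on the C1–C2 bond of ring A: C1 hangs from the quaternary carbon C10 and C2, through C3, from the quaternary carbon C4. A vinyl group on C10 and an allyl group on C4, held trans across C5–C10 of ring B, are therefore joined by ring-closing metathesis. In one operation this closes ring A as the trans-fused decalin and leaves only a C1=C2 alkene to saturate. The precursor is a monocyclic cyclohexenyl triflate made from (R)-carvone, whose stereocentre becomes C5.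

Key step: step 6

Remark: (R)-(−)-carvone and (E)-1,2-bis(tributylstannyl)ethene are taken as commercial. Compound 3 is used as its C6 epimer mixture, since that centre is re-enolised in step 2.

Step 1
Reactants: 1 (R)-(−)-carvone
Product: 3 (5R)-2,6-dimethyl-5-(prop-1-en-2-yl)cyclohex-2-en-1-one (6-methylcarvone, C6 epimer mixture), via lithium α′-dienolate of carvone 2 (not isolated)
Conditions: LDA (LiN(i-Pr)2), THF, −78 °C; MeI, −78 to 0 °C
Reagents that add atoms: iodomethane, CI
Why: Enolate alkylation: LDA removes the kinetic α′-proton of the enone (C6) and the cross-conjugated dienolate is C-methylated, the C6 configuration being irrelevant because this centre is re-enolised in step 2 while C5 is untouched.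

Step 2
Reactants: 3 6-methylcarvone
Product: 5 (5S,6S)-6-ethenyl-2,6-dimethyl-5-(prop-1-en-2-yl)cyclohex-2-en-1-one (vinyl trans, methyl cis to the isopropenyl group), via lithium α′-dienolate of 6-methylcarvone 4 (not isolated)
Conditions: LDA (LiN(i-Pr)2), THF, −78 °C; then vinyl bromide, Pd2(dba)3 (cat.), P(t-Bu)3 (cat.), −78 to 23 °C
Reagents that add atoms: vinyl bromide, C=CBr
Why: Palladium-catalysed α-alkenylation of a preformed ketone enolate: the only α-proton (C6) is removed irreversibly, vinyl bromide adds oxidatively to zerovalent palladium, and the vinylpalladium unit is delivered to the enolate face anti to the C5 isopropenyl group, so that reductive elimination should set the quaternary centre (future C10) with vinyl trans and methyl cis to the C5 substituent.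

Step 3
Reactants: 5 (5S,6S)-6-ethenyl-2,6-dimethyl-5-(prop-1-en-2-yl)cyclohex-2-en-1-one
Product: 7 (5S,6S)-6-ethenyl-2,6-dimethyl-5-(prop-1-en-2-yl)cyclohex-1-en-1-yl trifluoromethanesulfonate, via lithium enolate of the 2,3-dihydro ketone 6 (not isolated)
Conditions: L-Selectride (LiBH(s-Bu)3), THF, −78 °C; then PhNTf2, −78 to 23 °C
Reagents that add atoms: N-phenylbis(trifluoromethanesulfonimide), O=S(=O)(N(c1ccccc1)S(=O)(=O)C(F)(F)F)C(F)(F)F
Why: Conjugate reduction followed by enolate triflation: the bulky hydride attacks the unsubstituted β-carbon because the carbonyl is shielded by the adjacent quaternary carbon, and O-sulfonylation of the regiodefined enolate fixes the future C8=C9 alkene as a tetrasubstituted enol triflate without touching C5 or C6.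

Step 4
Reactants: 7 (5S,6S)-6-ethenyl-2,6-dimethyl-5-(prop-1-en-2-yl)cyclohex-1-en-1-yl trifluoromethanesulfonate
Product: 8 (5R,6S)-5-(2-bromopropan-2-yl)-6-ethenyl-2,6-dimethylcyclohex-1-en-1-yl trifluoromethanesulfonate
Conditions: HBr (33% in AcOH), CH2Cl2, 0 °C
Reagents that add atoms: hydrogen bromide, Br
Why: Markovnikov hydrobromination: the 1,1-disubstituted isopropenyl alkene is protonated to a tertiary cation far faster than the monosubstituted vinyl group or the electron-poor enol triflate alkene, and bromide capture gives the tertiary bromide with no stereocentre created (the descriptor at C5 changes only through CIP priorities).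

Step 5
Reactants: 8 (5R,6S)-5-(2-bromopropan-2-yl)-6-ethenyl-2,6-dimethylcyclohex-1-en-1-yl trifluoromethanesulfonate
Product: 9 (5S,6S)-6-ethenyl-2,6-dimethyl-5-(2-methylpent-4-en-2-yl)cyclohex-1-en-1-yl trifluoromethanesulfonate
Conditions: allylSnBu3 (4 equiv), AIBN (cat.), PhH, 80 °C
Reagents that add atoms: allyltributylstannane, C=CC[Sn](CCCC)(CCCC)CCCC
Why: Keck radical allylation: tributylstannyl radical abstracts bromine, the tertiary radical adds to the terminus of the allylstannane and β-scission of tributylstannyl carries the chain, which builds the quaternary gem-dimethyl carbon (future C4) without a new stereocentre, cyclisation onto the vinyl or triflate alkene being a disfavoured 5-endo process.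

Step 6
Reactants: 9 (5S,6S)-6-ethenyl-2,6-dimethyl-5-(2-methylpent-4-en-2-yl)cyclohex-1-en-1-yl trifluoromethanesulfonate
Product: 10 (4aS,8aS)-2,5,5,8a-tetramethyl-3,4,4a,5,6,8a-hexahydronaphthalen-1-yl trifluoromethanesulfonate
Conditions: second-generation Grubbs catalyst RuCl2(=CHPh)(H2IMes)(PCy3) (5 mol %), CH2Cl2 (0.01 M), 40 °C
Reagents that add atoms: none
Why: Ring-closing olefin metathesis: the ruthenium benzylidene first exchanges with the unhindered allyl terminus on C4, and the new alkylidene adds [2+2] to the C10 vinyl group and cycloreverts, expelling ethene and forming the C1=C2 bond. The closest known reaction type is the RCM of 1,7-dienes to cyclohexenes that carry an allylic quaternary carbon. Ring A closes as a six-membered carbocycle with an endocyclic cis alkene, and it can only be trans-fused to ring B because the two arms sit trans across the C5–C10 bond. No stereocentre is formed; C5 and C10 are carried over from 9 and are not epimerisable under these neutral conditions. The step needs chemoselectivity against the C8=C9 alkene and against intermolecular metathesis: the former is tetrasubstituted and deactivated by the triflate, and the two fully substituted carbons C4 and C10 (gem-dialkyl effect) together with high dilution favour cyclisation.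

Step 7
Reactants: 10 (4aS,8aS)-2,5,5,8a-tetramethyl-3,4,4a,5,6,8a-hexahydronaphthalen-1-yl trifluoromethanesulfonate (2 equiv), 11 (E)-1,2-bis(tributylstannyl)ethene
Product: 12 (E)-1,2-bis[(4aS,8aS)-2,5,5,8a-tetramethyl-3,4,4a,5,6,8a-hexahydronaphthalen-1-yl]ethene
Conditions: Pd2(dba)3 (cat.), AsPh3, LiCl, NMP, 60 °C
Reagents that add atoms: none
Why: Twofold Stille coupling: chloride-assisted oxidative addition of the hindered cyclohexenyl triflate to zerovalent palladium, transmetalation from each tin terminus of the ethene linchpin and reductive elimination should form both C9–C11 bonds, while the ring-A alkene is inert and no stereocentre is involved.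

Step 8
Reactants: 12 (E)-1,2-bis[(4aS,8aS)-2,5,5,8a-tetramethyl-3,4,4a,5,6,8a-hexahydronaphthalen-1-yl]ethene
Product: 13 1,2-bis[(4aS,8aS)-2,5,5,8a-tetramethyl-3,4,4a,5,6,7,8,8a-octahydronaphthalen-1-yl]ethane (CNP0372467.1)
Conditions: TsNHNH2 (excess, in portions), NaOAc, THF/H2O, reflux
Reagents that add atoms: none
Why: Diimide reduction: concerted syn transfer of H2 from diimide should saturate the three 1,2-disubstituted alkenes (C1=C2, C1′=C2′ and C11=C11′) while the tetrasubstituted C8=C9 alkenes do not react at a useful rate, and since no metal hydride is involved there is no alkene migration or 1,4-addition and no stereocentre is created or disturbed.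

**Compound list**

1 | (R)-(−)-carvone, (5R)-2-methyl-5-(prop-1-en-2-yl)cyclohex-2-en-1-one | CC1=CC[C@H](CC1=O)C(C)=C | starting material
2 | lithium α′-dienolate of carvone (not isolated) | [Li]OC1=C[C@H](C(C)=C)CC=C1C | intermediate
3 | (5R)-2,6-dimethyl-5-(prop-1-en-2-yl)cyclohex-2-en-1-one, C6 epimer mixture | O=C1C(C)=CC[C@@H](C(C)=C)C1C | intermediate
4 | lithium α′-dienolate of 6-methylcarvone (not isolated) | [Li]OC1=C(C)[C@H](C(C)=C)CC=C1C | intermediate
5 | (5S,6S)-6-ethenyl-2,6-dimethyl-5-(prop-1-en-2-yl)cyclohex-2-en-1-one | O=C1C(C)=CC[C@@H](C(C)=C)[C@]1(C)C=C | intermediate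
6 | lithium (5S,6S)-6-ethenyl-2,6-dimethyl-5-(prop-1-en-2-yl)cyclohex-1-en-1-olate (not isolated) | [Li]OC1=C(C)CC[C@@H](C(C)=C)[C@]1(C)C=C | intermediate
7 | (5S,6S)-6-ethenyl-2,6-dimethyl-5-(prop-1-en-2-yl)cyclohex-1-en-1-yl trifluoromethanesulfonate | O=S(=O)(OC1=C(C)CC[C@@H](C(C)=C)[C@]1(C)C=C)C(F)(F)F | intermediate
8 | (5R,6S)-5-(2-bromopropan-2-yl)-6-ethenyl-2,6-dimethylcyclohex-1-en-1-yl trifluoromethanesulfonate | O=S(=O)(OC1=C(C)CC[C@@H](C(C)(C)Br)[C@]1(C)C=C)C(F)(F)F | intermediate
9 | (5S,6S)-6-ethenyl-2,6-dimethyl-5-(2-methylpent-4-en-2-yl)cyclohex-1-en-1-yl trifluoromethanesulfonate | O=S(=O)(OC1=C(C)CC[C@@H](C(C)(C)CC=C)[C@]1(C)C=C)C(F)(F)F | intermediate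
10 | (4aS,8aS)-2,5,5,8a-tetramethyl-3,4,4a,5,6,8a-hexahydronaphthalen-1-yl trifluoromethanesulfonate | O=S(=O)(OC1=C(C)CC[C@H]2C(C)(C)CC=C[C@]12C)C(F)(F)F | intermediate
11 | (E)-1,2-bis(tributylstannyl)ethene | CCCC[Sn](CCCC)(CCCC)/C=C/[Sn](CCCC)(CCCC)CCCC | starting material
12 | (E)-1,2-bis[(4aS,8aS)-2,5,5,8a-tetramethyl-3,4,4a,5,6,8a-hexahydronaphthalen-1-yl]ethene | CC1=C(/C=C/C2=C(C)CC[C@H]3C(C)(C)CC=C[C@]23C)[C@@]2(C)C=CCC(C)(C)[C@@H]2CC1 | intermediate
13 | 1,2-bis[(4aS,8aS)-2,5,5,8a-tetramethyl-3,4,4a,5,6,7,8,8a-octahydronaphthalen-1-yl]ethane | CC1=C(CCC2=C(C)CC[C@H]3C(C)(C)CCC[C@]23C)[C@@]2(C)CCCC(C)(C)[C@@H]2CC1 | target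

**Totals.** Total step count: 8. Longest linear sequence: 8 steps, from (R)-carvone.

**Steps most likely to fail**

1. Step 2. Reductive elimination at the congested, fully substituted enolate carbon may be slow. Proton transfer could equilibrate the cross-conjugated dienolate to the linear dienolate, which would be vinylated at C2. Facial selectivity could also erode. The fallback sets out from 3 and comes back at 5. The kinetic dienolate 4 (LDA, THF, −78 °C) is added to acetaldehyde to give the aldol (5S,6R)-6-(1-hydroxyethyl)-2,6-dimethyl-5-(prop-1-en-2-yl)cyclohex-2-en-1-one F1 (either carbinol epimer), the small electrophile again entering anti to the isopropenyl group. Dehydration with Burgess reagent (PhH, 50 °C) can only eliminate toward the methyl group, because the neighbouring carbon is quaternary, and should give 5.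

2. Step 7. The coupling may stall after the first C–C bond, since the mono-coupled alkenylstannane is as hindered as the triflate, and protodestannylation or homocoupling may then compete. The fallback sets out from 10 and comes back at 13. Stille coupling of 10 with tributyl(vinyl)stannane (Pd2(dba)3, AsPh3, LiCl, NMP) should give (4aS,8aS)-1-ethenyl-2,5,5,8a-tetramethyl-3,4,4a,5,6,8a-hexahydronaphthalene F2. Hydroboration of its terminal vinyl group with 9-BBN (THF, 23 °C) gives 9-[2-((4aS,8aS)-2,5,5,8a-tetramethyl-3,4,4a,5,6,8a-hexahydronaphthalen-1-yl)ethyl]-9-borabicyclo[3.3.1]nonane F3, which is not isolated. B-alkyl Suzuki–Miyaura coupling of it with a second equivalent of 10 (PdCl2(dppf), Cs2CO3, DMF/THF/H2O, 60 °C) gives 1,2-bis[(4aS,8aS)-2,5,5,8a-tetramethyl-3,4,4a,5,6,8a-hexahydronaphthalen-1-yl]ethane F4. Diimide reduction of its two ring-A alkenes, under the conditions of step 8, gives 13.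

3. Step 5. The tertiary bromide may lose HBr thermally before the chain propagates, or the congested tertiary radical may be captured too slowly by the stannane. The fallback sets out from 8 and comes back at 9 and makes no new compound (F0). It replaces the radical by a cation: 8 is ionised with TiCl4 in CH2Cl2 at −78 °C in the presence of allyltrimethylsilane, and the tertiary cation is captured by the allylsilane to give 9 directly. The vinyl triflate and the vinyl group are poor nucleophiles and should not interfere.

**Further compounds**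

F1 | step 2 | (5S,6R)-6-(1-hydroxyethyl)-2,6-dimethyl-5-(prop-1-en-2-yl)cyclohex-2-en-1-one | O=C1C(C)=CC[C@@H](C(C)=C)[C@]1(C)C(C)O
F2 | step 7 | (4aS,8aS)-1-ethenyl-2,5,5,8a-tetramethyl-3,4,4a,5,6,8a-hexahydronaphthalene | C=CC1=C(C)CC[C@H]2C(C)(C)CC=C[C@]12C
F3 | step 7 | 9-[2-((4aS,8aS)-2,5,5,8a-tetramethyl-3,4,4a,5,6,8a-hexahydronaphthalen-1-yl)ethyl]-9-borabicyclo[3.3.1]nonane | C(CB1C2CCCC1CCC2)C1=C(C)CC[C@H]2C(C)(C)CC=C[C@]12C
F4 | step 7 | 1,2-bis[(4aS,8aS)-2,5,5,8a-tetramethyl-3,4,4a,5,6,8a-hexahydronaphthalen-1-yl]ethane | CC1=C(CCC2=C(C)CC[C@H]3C(C)(C)CC=C[C@]23C)[C@@]2(C)C=CCC(C)(C)[C@@H]2CC1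
F0 | step 5 | none | none
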